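**Retrosynthetic overview**

1. The bridgehead benzoyl group is removed last (bridgehead lithiation–acylation), leaving a benzoyl-free cage tetraketone.
2. Key disconnection: the bond from the cage ketone carbon next to the geranyl-bearing bridgehead to the fully substituted carbon shared by the trione ring and the cyclopentanone. These two carbons, the cyclopentanone CH2 and its C=O form a 1,4-diketone, so the quaternary carbon is the β-carbon of a cyclopentenone and is made by an intramolecular Stetter addition; the ring-fusion CH is then γ to that carbonyl and can epimerise.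
3. The Stetter precursor is a bicyclo[4.3.1]decane keto aldehyde with a fused cyclopentenone. A Mukaiyama aldol joins the cyclohexanone α-carbon to the formyl carbon of a β-bromo enal (from 2,2-dimethylcyclopentane-1,3-dione), a nickel-catalysed C(sp3)–C(sp2) reductive coupling closes the seven-membered ring, and MnO2 gives the ketone.
4. The cyclohexanone comes from dimedone ethyl enol ether: catalytic asymmetric hydroxymethylation (the only externally controlled stereocentre), reductive enone transposition, reductive formylation and Pd-catalysed geranylation (quaternary carbon, formyl cis to CH2Br).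
5. Ring order: cyclohexanone and cyclopentene (from the two diketones), then the first seven-membered ring (step 10), then the trione ring together with the second seven-membered ring, which closes the cage (step 12).

Key step: step 12

Remark on the chemistry: the (S,S)-ligand of step 2 is assumed to give the 6R alcohol; if the sense of induction is opposite, the (R,R)-ligand is used.
Remark on the drawings: the formyl ketone of step 5 is drawn as its chelated enol, and the hydroxy and keto aldehydes of steps 9 to 11 are drawn open-chain, although lactol and enol forms are expected to be present.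

Step 1
Reactants: 1 3-ethoxy-5,5-dimethylcyclohex-2-en-1-one
Product: 3 [(5-ethoxy-3,3-dimethylcyclohexa-1,5-dien-1-yl)oxy]trimethylsilane, via lithium dienolate 2 (not isolated)
Conditions: LiN(i-Pr)2, THF, −78 °C; then Me3SiCl, −78 °C to rt
Reagents that add atoms: chlorotrimethylsilane C[Si](C)(C)Cl
Why: Kinetic deprotonation of the vinylogous ester takes place at the α′ CH2 and O-silylation traps the cross-conjugated enolate as the silyl dienol ether needed for a Lewis-acid-catalysed aldol (enolate silylation).

Step 2
Reactants: 3 [(5-ethoxy-3,3-dimethylcyclohexa-1,5-dien-1-yl)oxy]trimethylsilane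
Product: 4 (6R)-3-ethoxy-6-(hydroxymethyl)-5,5-dimethylcyclohex-2-en-1-one
Conditions: aq. HCHO, Sc(OTf)3 (10 mol %), (S,S)-6,6'-bis(1-hydroxy-2,2-dimethylpropyl)-2,2'-bipyridine (12 mol %), DME/H2O, −20 °C
Reagents that add atoms: formaldehyde C=O
Why: A Mukaiyama-type aldol addition of the silicon enolate to formaldehyde under chiral scandium–bipyridine catalysis (catalytic asymmetric hydroxymethylation) forms the C–CH2OH bond at the enol ether terminus, and the ligand-shielded enolate face should set the R stereocentre on which all later stereochemistry depends.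

Step 3
Reactants: 4 (6R)-3-ethoxy-6-(hydroxymethyl)-5,5-dimethylcyclohex-2-en-1-one
Product: 6 (4R)-4-(hydroxymethyl)-5,5-dimethylcyclohex-2-en-1-one, via allylic alcohol 5 (not isolated)
Conditions: i-Bu2AlH (2.5 equiv), CH2Cl2, −78 °C; then 1 M HCl, THF, 0 °C to rt
Reagents that add atoms: water O
Why: In this Stork–Danheiser reductive transposition, 1,2-reduction of the vinylogous ester carbonyl followed by acid hydrolysis of the enol ether with loss of the allylic hydroxyl gives the transposed enone, removes the carbonyl that is no longer needed and leaves the stereocentre untouched.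

Step 4
Reactants: 6 (4R)-4-(hydroxymethyl)-5,5-dimethylcyclohex-2-en-1-one
Product: 7 (4R)-4-(bromomethyl)-5,5-dimethylcyclohex-2-en-1-one
Conditions: CBr4, PPh3, CH2Cl2, 0 °C
Reagents that add atoms: carbon tetrabromide BrC(Br)(Br)Br
Why: The Appel bromination of the primary alcohol runs under neutral conditions, so the γ-hydrogen of the enone is not removed and vinylogous elimination should not occur.

Step 5
Reactants: 7 (4R)-4-(bromomethyl)-5,5-dimethylcyclohex-2-en-1-one
Product: 9 (2Z,4R)-4-(bromomethyl)-2-(hydroxymethylidene)-5,5-dimethylcyclohexan-1-one, via lithium enolate 8 (not isolated)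
Conditions: LiBH(s-Bu)3 (L-Selectride), THF, −78 °C; then HCO2CH2CF3, −78 to 0 °C; aq. NH4Cl
Reagents that add atoms: 2,2,2-trifluoroethyl formate O=COCC(F)(F)F
Why: Conjugate hydride addition of the bulky borohydride to the β-unsubstituted enone gives the regiodefined enolate, which is C-formylated by the trifluoroethyl formate (Claisen-type formylation of an enolate).

Step 6
Reactants: 9 (2Z,4R)-4-(bromomethyl)-2-(hydroxymethylidene)-5,5-dimethylcyclohexan-1-one; 10 geranyl acetate
Product: 12 (1R,5R)-5-(bromomethyl)-1-[(2E)-3,7-dimethylocta-2,6-dien-1-yl]-4,4-dimethyl-2-oxocyclohexane-1-carbaldehyde, via sodium enolate 11 (not isolated)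
Conditions: NaH, THF, 0 °C; then Pd(PPh3)4 (5 mol %), 10, rt
Reagents that add atoms: none
Why: In this Tsuji–Trost allylation the soft formyl-ketone enolate attacks the π-geranyl palladium complex on carbon and at its unsubstituted terminus (E olefin kept), the allyl group entering axially on the ring face opposite to the bromomethyl group, which should set the quaternary stereocentre with the formyl group cis to CH2Br.

Step 7
Reactants: 12 (1R,5R)-5-(bromomethyl)-1-[(2E)-3,7-dimethylocta-2,6-dien-1-yl]-4,4-dimethyl-2-oxocyclohexane-1-carbaldehyde
Product: 13 (1S,5R)-5-(bromomethyl)-1-[(2E)-3,7-dimethylocta-2,6-dien-1-yl]-4,4-dimethyl-2-[(trimethylsilyl)oxy]cyclohex-2-ene-1-carbaldehyde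
Conditions: Me3SiOTf, Et3N, CH2Cl2, 0 °C
Reagents that add atoms: trimethylsilyl trifluoromethanesulfonate C[Si](C)(C)OS(=O)(=O)C(F)(F)F
Why: Soft enolisation–silylation can only involve the remaining α-CH2 because the other α-carbon is quaternary and the formyl group has no α-hydrogen, so a single silyl enol ether should form.

Step 8
Reactants: 14 2,2-dimethylcyclopentane-1,3-dione
Product: 15 2-bromo-3,3-dimethyl-4-oxocyclopent-1-ene-1-carbaldehyde
Conditions: PBr3, DMF, CHCl3, 0 °C to rt; then aq. NaOAc
Reagents that add atoms: N,N-dimethylformamide CN(C)C=O; phosphorus tribromide BrP(Br)Br; water O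
Why: The Vilsmeier–Haack–Arnold bromoformylation converts one enolisable ketone of the symmetrical dione into a β-bromo enal by formylation of the α-CH2 and exchange of the carbonyl oxygen for bromide.

Step 9
Reactants: 13 (1S,5R)-5-(bromomethyl)-1-[(2E)-3,7-dimethylocta-2,6-dien-1-yl]-4,4-dimethyl-2-[(trimethylsilyl)oxy]cyclohex-2-ene-1-carbaldehyde; 15 2-bromo-3,3-dimethyl-4-oxocyclopent-1-ene-1-carbaldehyde
Product: 16 (1R,3S,5R)-5-(bromomethyl)-3-[(2-bromo-3,3-dimethyl-4-oxocyclopent-1-en-1-yl)(hydroxy)methyl]-1-[(2E)-3,7-dimethylocta-2,6-dien-1-yl]-4,4-dimethyl-2-oxocyclohexane-1-carbaldehyde (both carbinol epimers)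
Conditions: BF3·OEt2, CH2Cl2, −78 °C; then aq. NaHCO3 and dilute HCl/THF
Reagents that add atoms: none
Why: The BF3-mediated Mukaiyama aldol addition should join the silyl enol ether to the accessible conjugated formyl group of 15 rather than to the neopentyl formyl group of 13, the aldehyde approaching anti to the axial geranyl group so that the new side chain is cis to CH2Br and CHO, while the carbinol configuration is of no consequence.

Step 10
Reactants: 16 (1R,3S,5R)-5-(bromomethyl)-3-[(2-bromo-3,3-dimethyl-4-oxocyclopent-1-en-1-yl)(hydroxy)methyl]-1-[(2E)-3,7-dimethylocta-2,6-dien-1-yl]-4,4-dimethyl-2-oxocyclohexane-1-carbaldehyde (both carbinol epimers)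
Product: 17 bicyclo[4.3.1]decane allylic alcohol formed by joining the CH2Br carbon of 16 to its bromoalkene carbon (cyclohexanone bridged by CH2–C=C–CH(OH); C=C shared by the dimethylcyclopentenone; bridgehead hydrogens exo; formyl group on the side of the new bridge)
Conditions: NiBr2(MeOCH2CH2OMe) (20 mol %), 4,4'-di-tert-butyl-2,2'-bipyridine (20 mol %), Mn powder, NaI, N,N-dimethylacetamide, 40 °C, high dilution
Reagents that add atoms: none
Why: A nickel-catalysed reductive cross-electrophile coupling joins the primary alkyl bromide (alkyl radical captured by nickel) to the alkenyl bromide (oxidative addition) and closes the seven-membered ring between the two cis side chains, which the six-membered lactol between carbinol and formyl group is expected to hold diaxial.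

Step 11
Reactants: 17 bicyclo[4.3.1]decane allylic alcohol
Product: 18 bicyclo[4.3.1]decane 1,3-diketo aldehyde carrying the fused tetrasubstituted cyclopentenone (carbinol of 17 oxidised to the ketone)
Conditions: MnO2, CH2Cl2, rt
Reagents that add atoms: none
Why: MnO2 oxidises only the allylic secondary alcohol (allylic alcohol oxidation), which should leave the aldehyde and its lactol form alone and give the 1,3-diketone at a stage where the enone β-carbon no longer carries a leaving group.

Step 12
Reactants: 18 bicyclo[4.3.1]decane 1,3-diketo aldehyde carrying the fused tetrasubstituted cyclopentenone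
Product: 20 benzoyl-free cage tetraketone (the target with H in place of the bridgehead benzoyl group), via ene-dione tautomer 19 (not isolated)
Conditions: 3-benzyl-5-(2-hydroxyethyl)-4-methylthiazolium chloride (30 mol %), DBU (1.3 equiv), THF, 50 °C
Reagents that add atoms: none
Why: DBU converts the tetrasubstituted enone 18 through its dienolate into the conjugated ene-dione 19, whose ring-fusion CH (γ to the cyclopentenone carbonyl) epimerises freely, while the thiazol-2-ylidene adds to the formyl group to give the acyl-anion equivalent, which adds to the β-carbon of the cyclopentenone and then releases the catalyst. The closest known reaction type is the intramolecular Stetter reaction onto a β,β-disubstituted Michael acceptor that creates a quaternary carbon. The new bond closes the six-membered trione ring in a 6-exo-trig mode (attack at the CH= carbon would be 7-endo) and, counted along the CH2 tether, the second seven-membered carbocycle in a 7-exo-trig mode, which completes the homoadamantane-type cage. The quaternary carbon is fixed by the two tethers, since attack can only come from the face that carries the first seven-membered ring, and the ring-fusion CH should be set by dynamic kinetic resolution, because with the ketone branch lying in the enone plane only one epimer brings the acceptor carbon within reach of the formyl carbon. The step needs the irreversible acyl-anion addition to outrun deformylation of the non-enolisable β-keto aldehyde and the reversible aldol or oxa-Michael additions of the enolised 1,3-diketone and dienolate; the doubly activated ene-dione and the rigid bicyclo[4.3.1]decane, which holds the two carbons close, are what should secure this.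

Step 13
Reactants: 20 benzoyl-free cage tetraketone; 21 benzoyl chloride
Product: 25 target CNP0110281.1, via silyl enol ether 22 (not isolated), via bridgehead lithium compound 23 (not isolated), via benzoylated silyl enol ether 24 (not isolated)
Conditions: LiN(i-Pr)2, Me3SiCl, THF, −78 °C; then lithium 2,2,6,6-tetramethylpiperidide, −78 to −40 °C; then 21, −78 °C to rt; then 1 M HCl
Reagents that add atoms: none
Why: After the only enolisable ketone is masked in situ as its silyl enol ether, the bridgehead C–H flanked by two ketones is lithiated by the hindered amide and C-acylated by benzoyl chloride (bridgehead lithiation–acylation of a bicyclo[3.3.1]nonane trione), the cage fixing the configuration and the acid work-up freeing the cyclopentanone.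

**Compound list**

1 | 3-ethoxy-5,5-dimethylcyclohex-2-en-1-one (dimedone ethyl enol ether) | CCOC1=CC(=O)CC(C)(C)C1 | starting material
2 | lithium 5-ethoxy-3,3-dimethylcyclohexa-1,5-dien-1-olate | [Li]OC1=CC(C)(C)CC(OCC)=C1 | intermediate (not isolated)
3 | [(5-ethoxy-3,3-dimethylcyclohexa-1,5-dien-1-yl)oxy]trimethylsilane | CCOC1=CC(O[Si](C)(C)C)=CC(C)(C)C1 | intermediate
4 | (6R)-3-ethoxy-6-(hydroxymethyl)-5,5-dimethylcyclohex-2-en-1-one | CCOC1=CC(=O)[C@@H](CO)C(C)(C)C1 | intermediate
5 | (6R)-3-ethoxy-6-(hydroxymethyl)-5,5-dimethylcyclohex-2-en-1-ol (both carbinol epimers) | CCOC1=CC(O)[C@@H](CO)C(C)(C)C1 | intermediate (not isolated)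
6 | (4R)-4-(hydroxymethyl)-5,5-dimethylcyclohex-2-en-1-one | O=C1C=C[C@@H](CO)C(C)(C)C1 | intermediate
7 | (4R)-4-(bromomethyl)-5,5-dimethylcyclohex-2-en-1-one | O=C1C=C[C@@H](CBr)C(C)(C)C1 | intermediate
8 | lithium (4R)-4-(bromomethyl)-5,5-dimethylcyclohex-1-en-1-olate | [Li]OC1=CC[C@@H](CBr)C(C)(C)C1 | intermediate (not isolated)
9 | (2Z,4R)-4-(bromomethyl)-2-(hydroxymethylidene)-5,5-dimethylcyclohexan-1-one | O/C=C1\C(=O)CC(C)(C)[C@H](CBr)C1 | intermediate
10 | geranyl acetate, (2E)-3,7-dimethylocta-2,6-dien-1-yl acetate | CC(C)=CCC/C(C)=C/COC(C)=O | starting material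
11 | sodium enolate of 9 | [Na]O/C=C1\C(=O)CC(C)(C)[C@H](CBr)C1 | intermediate (not isolated)
12 | (1R,5R)-5-(bromomethyl)-1-[(2E)-3,7-dimethylocta-2,6-dien-1-yl]-4,4-dimethyl-2-oxocyclohexane-1-carbaldehyde (CHO cis to CH2Br) | CC(C)=CCC/C(C)=C/C[C@]1(C=O)C[C@@H](CBr)C(C)(C)CC1=O | intermediate
13 | (1S,5R)-5-(bromomethyl)-1-[(2E)-3,7-dimethylocta-2,6-dien-1-yl]-4,4-dimethyl-2-[(trimethylsilyl)oxy]cyclohex-2-ene-1-carbaldehyde | CC(C)=CCC/C(C)=C/C[C@]1(C=O)C[C@@H](CBr)C(C)(C)C=C1O[Si](C)(C)C | intermediate
14 | 2,2-dimethylcyclopentane-1,3-dione | CC1(C)C(=O)CCC1=O | starting material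
15 | 2-bromo-3,3-dimethyl-4-oxocyclopent-1-ene-1-carbaldehyde | O=CC1=C(Br)C(C)(C)C(=O)C1 | intermediate
16 | (1R,3S,5R)-5-(bromomethyl)-3-[(2-bromo-3,3-dimethyl-4-oxocyclopent-1-en-1-yl)(hydroxy)methyl]-1-[(2E)-3,7-dimethylocta-2,6-dien-1-yl]-4,4-dimethyl-2-oxocyclohexane-1-carbaldehyde (both carbinol epimers; CHO, CH2Br and the carbinol side chain all cis) | CC(C)=CCC/C(C)=C/C[C@]1(C=O)C[C@@H](CBr)C(C)(C)[C@@H](C(O)C2=C(Br)C(C)(C)C(=O)C2)C1=O | intermediate
17 | bicyclo[4.3.1]decane allylic alcohol: 16 ring-closed between the former CH2Br carbon and the former C–Br alkene carbon; bridgehead hydrogens exo, formyl group on the side of the new bridge, both carbinol epimers | CC(C)=CCC/C(C)=C/C[C@]1(C=O)C[C@H]2CC3=C(CC(=O)C3(C)C)C(O)[C@@H](C1=O)C2(C)C | intermediate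
18 | bicyclo[4.3.1]decane 1,3-diketo aldehyde with fused tetrasubstituted cyclopentenone (17 with the carbinol oxidised) | CC(C)=CCC/C(C)=C/C[C@]1(C=O)C[C@H]2CC3=C(CC(=O)C3(C)C)C(=O)[C@@H](C1=O)C2(C)C | intermediate
19 | ene-dione tautomer of 18 (cyclopent-2-enone; ring-fusion CH in the configuration that cyclises, in base-mediated equilibrium with its epimer and with 18) | CC(C)=CCC/C(C)=C/C[C@]1(C=O)C[C@H]2C[C@H]3C(C)(C)C(=O)C=C3C(=O)[C@@H](C1=O)C2(C)C | intermediate (not isolated)
20 | benzoyl-free cage tetraketone (target with H at the bridgehead between the two ring ketones next to the CMe2 bridge) | CC(C)=CCC/C(C)=C/C[C@@]12C[C@H]3C[C@H]4C(C)(C)C(=O)C[C@]4(C1=O)C(=O)[C@@H](C2=O)C3(C)C | intermediate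
21 | benzoyl chloride | O=C(Cl)c1ccccc1 | starting material
22 | trimethylsilyl enol ether of the cyclopentanone of 20 | CC(C)=CCC/C(C)=C/C[C@@]12C[C@H]3C[C@H]4C(C)(C)C(O[Si](C)(C)C)=C[C@]4(C1=O)C(=O)[C@@H](C2=O)C3(C)C | intermediate (not isolated)
23 | 22 lithiated at the bridgehead carbon between the two ring ketones | CC(C)=CCC/C(C)=C/C[C@@]12C[C@H]3C[C@H]4C(C)(C)C(O[Si](C)(C)C)=C[C@]4(C1=O)C(=O)[C@@]([Li])(C2=O)C3(C)C | intermediate (not isolated)
24 | bridgehead-benzoylated silyl enol ether | CC(C)=CCC/C(C)=C/C[C@@]12C[C@H]3C[C@H]4C(C)(C)C(O[Si](C)(C)C)=C[C@]4(C1=O)C(=O)[C@@](C(=O)c1ccccc1)(C2=O)C3(C)C | intermediate (not isolated)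
25 | target CNP0110281.1 | CC(C)=CCC/C(C)=C/C[C@@]12C[C@H]3C[C@H]4C(C)(C)C(=O)C[C@]4(C1=O)C(=O)[C@@](C(=O)c1ccccc1)(C2=O)C3(C)C | target

**Step count**

Total: 13 steps. Longest linear sequence: 12 steps (steps 1 to 7 and 9 to 13); step 8 makes building block 15.

**Steps most likely to fail, with fallbacks**

Most at risk is step 10 (nickel ring closure). Hydrodebromination of the primary bromide, or capture of the alkyl radical or alkylnickel species by the neighbouring formyl group, may outrun C–C coupling in the strained seven-membered transition state. The fallback reverses the order of the two C–C bonds; it sets out from 9 and 15 and comes back to the route at 17. The sodium enolate 11 of 9 (NaH, so that no acidic proton remains) is coupled intermolecularly with 15 under the same nickel conditions (NiBr2(MeOCH2CH2OMe), 4,4'-di-tert-butyl-2,2'-bipyridine, Mn), where there is neither ring strain nor a formyl group on the alkyl partner, and work-up should give the coupled formyl ketone enol F1. NaH, Pd(PPh3)4 and 10, as in step 6, then convert this enol into the geranylated keto dialdehyde F2. Soft enolisation of the cyclohexanone of this dialdehyde (MgBr2·OEt2, i-Pr2NEt, CH2Cl2) should trigger an intramolecular aldol addition of its only α-CH2 to the conjugated formyl group, which closes the seven-membered ring through the C–C(OH) bond, necessarily cis, and gives 17.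

Second is step 12 (key step). The carbene adduct of the hindered β-keto aldehyde may fragment (deformylation), or the acyl-anion equivalent may form too slowly, so that reversible aldol pathways or decomposition win. The fallback makes the same bond with natural polarity at the alcohol oxidation level; it sets out from 18 and comes back to the route at 20. After equilibration of 18 with 19 (catalytic DBU), [(Ph3P)CuH]6 in toluene/THF at −40 °C to rt should deliver hydride to the CH= carbon of the ene-dione, and the copper enolate at the future quaternary carbon should add to the formyl group (reductive aldol cyclisation) to give the cage carbinol F3. DMP (1,1,1-triacetoxy-1,1-dihydro-1,2-benziodoxol-3(1H)-one) in CH2Cl2 then oxidises this carbinol to 20. Only the epimer that can reach the formyl group closes, so this variant gives up the dynamic resolution.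

Third is step 2 (asymmetric hydroxymethylation). Poor facial discrimination on the hindered cross-conjugated enolate, or hydrolysis of the silyl enol ether before C–C bond formation, would erode the enantiomeric purity on which everything rests. The fallback separates the enantiomers enzymatically; it sets out from 1 and comes back to the route at 4. The lithium dienolate 2 of 1 (LiN(i-Pr)2, THF, −78 °C) is treated with monomeric formaldehyde to give the racemic hydroxymethyl ketone F4. Lipase-catalysed acylation of this racemate (Burkholderia cepacia lipase, vinyl acetate, t-BuOMe, rt) is assumed to acetylate the S enantiomer faster, giving the (6S)-acetate F5 and leaving the R alcohol 4, which is separated by chromatography. The acylation is run past half conversion so that the remaining alcohol is enantiomerically enriched at the cost of material.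

Further compounds
F1 | step 10 | (2Z)-4-[(2-formyl-5,5-dimethyl-4-oxocyclopent-1-en-1-yl)methyl]-2-(hydroxymethylidene)-5,5-dimethylcyclohexan-1-one (ring CH configured as in 9) | O/C=C1\C(=O)CC(C)(C)[C@H](CC2=C(C=O)CC(=O)C2(C)C)C1
F2 | step 10 | 1-[(2E)-3,7-dimethylocta-2,6-dien-1-yl]-5-[(2-formyl-5,5-dimethyl-4-oxocyclopent-1-en-1-yl)methyl]-4,4-dimethyl-2-oxocyclohexane-1-carbaldehyde (configured as 12, CHO cis to the cyclopentenylmethyl group) | CC(C)=CCC/C(C)=C/C[C@]1(C=O)C[C@@H](CC2=C(C=O)CC(=O)C2(C)C)C(C)(C)CC1=O
F3 | step 12 | cage carbinol: 20 with CH(OH) in place of the ketone formed in the key step (both carbinol epimers) | CC(C)=CCC/C(C)=C/C[C@@]12C[C@H]3C[C@H]4C(C)(C)C(=O)C[C@]4(C1O)C(=O)[C@@H](C2=O)C3(C)C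
F4 | step 2 | racemic 3-ethoxy-6-(hydroxymethyl)-5,5-dimethylcyclohex-2-en-1-one | CCOC1=CC(=O)C(CO)C(C)(C)C1
F5 | step 2 | [(1S)-4-ethoxy-6,6-dimethyl-2-oxocyclohex-3-en-1-yl]methyl acetate | CCOC1=CC(=O)[C@H](COC(C)=O)C(C)(C)C1
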